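**Retrosynthetic overview**
1. Target ⇐ photochemical deconjugation of the (Z)-9′-isobutylidene furanone 15, which sets C9′; 15 ⇐ aldol condensation of ring D methylene ketone 12 with isobutyraldehyde.
2. 12 ⇐ one anodic cascade from the acyclic vinyl hydroquinone 7: quinone formation, intramolecular vinyl quinone Diels–Alder (C2′–C6′ and C3–C7′, rings B and C together), re-oxidation, oxa-Michael spiro-closure (O–C3, ring D).
3. 7 ⇐ Heck coupling of bromohydroquinone (ring A) with the α′-hydroxy enone 5.
4. 5 ⇐ (S)-linalool by allylic oxidation and carbene-catalysed hydroxymethylation; linalool supplies C3′, the only purchased stereocentre.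
5. Ring order: A (purchased) → B and C (one step) → D.

Assumption: (S)-(+)-linalool (coriandrol) of high enantiomeric purity is taken as the commercial chiral-pool material.

Locants used in the names: ring A = C1–C6 (C1 and C4 oxygenated, C2 carries the side chain, C3 is its ring neighbour). The side chain is C1′–C12′ counted from ring A, with methyls on C3′, C7′ and C11′. Ring B = C2, C3, C7′, C6′, C2′, C1′; ring C = C2′–C6′; ring D = O, C3, C7′, C8′, C9′.

**Step 1**
Reactants: 1 (S)-(+)-linalool
Product: 3 (2E,6S)-6-hydroxy-2,6-dimethylocta-2,7-dienal, via allylic alcohol 2 (not isolated)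
Conditions: SeO2 (1.2 equiv), 1,4-dioxane/H2O (20:1), 80 °C
Reagents that add atoms: selenium dioxide, O=[Se]=O
Why: Riley allylic oxidation (ene reaction then 2,3-sigmatropic shift) attacks the (E)-methyl of the trisubstituted alkene only and carries the intermediate alcohol on to the E-enal; the vinyl group has no allylic hydrogen and the carbinol stereocentre is untouched.

**Step 2**
Reactants: 3 (2E,6S)-6-hydroxy-2,6-dimethylocta-2,7-dienal; 4 paraformaldehyde
Product: 5 (3E,7S)-1,7-dihydroxy-3,7-dimethylnona-3,8-dien-2-one
Conditions: (CH2O)n (3 equiv), 3-benzyl-5-(2-hydroxyethyl)-4-methylthiazolium chloride (10 mol%), i-Pr2NEt (20 mol%), THF, 60 °C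
Reagents that add atoms: none
Why: N-heterocyclic-carbene (thiazolylidene) catalysed hydroxymethylation, a crossed acyloin reaction in which the Breslow intermediate of the enal reacts as an acyl anion (not a homoenolate) with formaldehyde, gives the α′-hydroxy enone with the E-alkene retained and no new stereocentre.

**Step 3**
Reactants: 5 (3E,7S)-1,7-dihydroxy-3,7-dimethylnona-3,8-dien-2-one; 6 2-bromobenzene-1,4-diol
Product: 7 vinyl hydroquinone 2-[(1′E,3′S,6′E)-3′,9′-dihydroxy-3′,7′-dimethyl-8′-oxonona-1′,6′-dienyl]benzene-1,4-diol
Conditions: Pd(OAc)2 (5 mol%), P(o-tol)3 (10 mol%), NaHCO3 (2.5 equiv), DMF, 90 °C, Ar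
Reagents that add atoms: none
Why: Mizoroki–Heck reaction in which the aryl group adds to the terminal carbon of the unhindered vinyl group and β-hydride elimination, possible only on the benzylic side because the carbinol carbon is quaternary, gives the E-styrene; the trisubstituted enone is inert, bicarbonate leaves the hydroquinone un-ionised and no stereocentre is touched.

**Step 4**
Reactants: 7 vinyl hydroquinone
Product: 12 tetracyclic ring D methylene furanone (3S,2′R,3′S,6′S,7′R), via vinyl quinone 8 (not isolated), via isoquinone methide 9 (not isolated), via tricyclic hydroquinone 10 (not isolated), via tricyclic quinone 11 (not isolated)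
Conditions: divided cell, graphite-felt anode, Pt cathode, +0.8 V vs Ag/AgCl, 4.1 F/mol, LiClO4 (0.1 M), 2,6-lutidine (4 equiv), MeCN (5 mM), 35 °C, catholyte AcOH/LiClO4/MeCN; then DBU (0.2 equiv), 25 °C
Reagents that add atoms: none
Why: Proposed new method: an anodically driven double-dehydrogenation cascade (closest known type: vinyl quinone Diels–Alder cascades triggered by chemical oxidants, and anodic hydroquinone-to-quinone oxidation; the one-pot electrochemical version ending in an oxa-Michael spiro-closure is not known) in which two-electron oxidation gives vinyl quinone 8, whose intramolecular Diels–Alder reaction forms C2′–C6′ and C3–C7′ through the endo transition state with the 3′-hydroxyl in the diene plane ("inside") and the 3′-methyl anti to the incoming E-enone, so that the linalool-derived C3′ fixes C6′ and C7′; adduct 9 aromatises to 10, which is re-oxidised at the same potential to quinone 11, the primary alcohol then adds 5-exo to C3 on the only face it can reach (cis to the acyl group on C7′, setting C3), and DBU equilibrates the γ-epimerisable C2′ to the trans ring B/C fusion because the cis isomer would put C3′ syn-axial to the 7′-methyl.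

**Step 5**
Reactants: 12 tetracyclic ring D methylene furanone; 13 isobutyraldehyde
Product: 15 (Z)-9′-(2-methylpropylidene) furanone, via aldol adduct 14 (not isolated)
Conditions: i-PrCHO (5 equiv), neutral Al2O3, CH2Cl2, 25 °C
Reagents that add atoms: none
Why: Aldol condensation (aurone-type) at C9′, the only enolisable α-position because C7′ is quaternary and the ring A carbonyls have no α-hydrogen, gives after dehydration the conjugated, thermodynamically preferred Z-alkylidene; no stereocentre is formed and C2′ already sits in its thermodynamic configuration.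

**Step 6**
Reactants: 15 (Z)-9′-(2-methylpropylidene) furanone
Product: 18 target CNP0156201.1, via E isomer 16 (not isolated), via dienol 17 (not isolated)
Conditions: hν (365 nm), 1,2-dimethylimidazole (20 mol%), degassed MeCN (2 mM), −40 °C
Reagents that add atoms: none
Why: Photodeconjugation of an α,β-unsaturated ketone: Z-to-E photoisomerisation brings the isopropyl methine hydrogen next to the C8′ carbonyl, photoenolisation by 1,5-hydrogen transfer gives dienol 17, and its base-mediated ketonisation protonates the α-carbon C9′ kinetically from the exposed convex face of the cis-fused ring D/ring B bicycle (the face opposite ring B), which leaves the isobutenyl group syn to ring B, i.e. (9′R), in a β,γ-unsaturated ketone that the weak base does not re-enolise at −40 °C.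

**Compound list**
1 | (S)-(+)-linalool, (3S)-3,7-dimethylocta-1,6-dien-3-ol | CC(C)=CCC[C@](C)(O)C=C | starting material
2 | (2E,6S)-2,6-dimethylocta-2,7-diene-1,6-diol (allylic alcohol, not isolated) | OC/C(C)=C/CC[C@](C)(O)C=C | intermediate
3 | (2E,6S)-6-hydroxy-2,6-dimethylocta-2,7-dienal | O=C/C(C)=C/CC[C@](C)(O)C=C | intermediate
4 | paraformaldehyde (formaldehyde equivalent) | C=O | starting material
5 | (3E,7S)-1,7-dihydroxy-3,7-dimethylnona-3,8-dien-2-one | OCC(=O)/C(C)=C/CC[C@](C)(O)C=C | intermediate
6 | 2-bromobenzene-1,4-diol (bromohydroquinone) | Oc1ccc(O)c(Br)c1 | starting material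
7 | vinyl hydroquinone, 2-[(1′E,3′S,6′E)-3′,9′-dihydroxy-3′,7′-dimethyl-8′-oxonona-1′,6′-dienyl]benzene-1,4-diol | OCC(=O)/C(C)=C/CC[C@](C)(O)/C=C/c1cc(O)ccc1O | intermediate
8 | vinyl quinone, the 1,4-benzoquinone of 7 (1′E,3′S,6′E; not isolated) | OCC(=O)/C(C)=C/CC[C@](C)(O)/C=C/C1=CC(=O)C=CC1=O | intermediate
9 | isoquinone methide, trans-fused endo Diels–Alder adduct (3S,2′R,3′S,6′S,7′R): ring A 5-ene-1,4-dione with C3–H and exocyclic C2=C1′, 7′-hydroxyacetyl (not isolated) | [C@H]23C(=O)C=CC(=O)C2=C[C@@H]2[C@H](CC[C@]2(C)O)[C@@]3(C)C(=O)CO | intermediate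
10 | tricyclic hydroquinone (3′S,6′S,7′R): aromatic ring A 1,4-diol, C1′=C2′ alkene in ring B, 7′-hydroxyacetyl (not isolated) | OCC(=O)[C@@]1(C)c2c(O)ccc(O)c2C=C2[C@@H]1CC[C@]2(C)O | intermediate
11 | tricyclic quinone (3′S,6′S,7′R): ring A 1,4-quinone (C2=C3), C1′=C2′ alkene, 7′-hydroxyacetyl (not isolated) | OCC(=O)[C@@]1(C)C2=C(C=C3[C@@H]1CC[C@]3(C)O)C(=O)C=CC2=O | intermediate
12 | tetracyclic ring D methylene furanone (3S,2′R,3′S,6′S,7′R): target skeleton carrying CH2 at C9′ | C1O[C@@]23C(=O)C=CC(=O)C2=C[C@@H]2[C@H](CC[C@]2(C)O)[C@@]3(C)C1=O | intermediate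
13 | isobutyraldehyde (2-methylpropanal) | CC(C)C=O | starting material
14 | aldol adduct, 9′-(1-hydroxy-2-methylpropyl) derivative of 12 (diastereomer mixture at C9′ and C10′, both centres lost on dehydration; not isolated) | CC(C)C(O)C1O[C@@]23C(=O)C=CC(=O)C2=C[C@@H]2[C@H](CC[C@]2(C)O)[C@@]3(C)C1=O | intermediate
15 | (Z)-9′-(2-methylpropylidene) furanone (3S,2′R,3′S,6′S,7′R), isopropyl cis to the ring D oxygen | CC(C)/C=C1\O[C@@]23C(=O)C=CC(=O)C2=C[C@@H]2[C@H](CC[C@]2(C)O)[C@@]3(C)C1=O | intermediate
16 | (E)-isomer of 15, isopropyl cis to the C8′ carbonyl (not isolated) | CC(C)/C=C1/O[C@@]23C(=O)C=CC(=O)C2=C[C@@H]2[C@H](CC[C@]2(C)O)[C@@]3(C)C1=O | intermediate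
17 | dienol, 8′-hydroxy-8′,9′-ene carrying the 9′-(2-methylprop-1-enyl) group, other stereocentres as in 15 (not isolated) | CC(C)=CC=1O[C@@]23C(=O)C=CC(=O)C2=C[C@@H]2[C@H](CC[C@]2(C)O)[C@@]3(C)C=1O | intermediate
18 | CNP0156201.1, (3S,2′R,3′S,6′S,7′R,9′R) | CC(C)=C[C@H]1O[C@@]23C(=O)C=CC(=O)C2=C[C@@H]2[C@H](CC[C@]2(C)O)[C@@]3(C)C1=O | target

**Totals and risks**
Total step count: 6. Longest linear sequence: 6 steps (1 → 18).

The three steps most likely to fail are steps 4, 6 and 5.

Step 4, the proposed anodic cascade, may fail through cathodic back-reduction or dimerisation of the quinones, through a sluggish cycloaddition between the electron-poor diene and the enone, or through over-isomerisation of quinone 11 under base. The fallback uses known chemistry, sets out from 7 and comes back at 12, and makes no compound outside the list (F0). The electrolysis is replaced by staged stoichiometric oxidation: Ag2O in benzene (25 → 45 °C) takes 7 through vinyl quinone 8 and adduct 9 to hydroquinone 10, which is isolated under argon. A separate oxidation with PhI(OAc)2 in MeCN then gives quinone 11, and Et3N followed by catalytic DBU closes ring D and equilibrates C2′ to give 12.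

Step 6, the photodeconjugation, may fail because the ring A enedione absorbs at the same wavelength, because the β,γ-unsaturated product can undergo a 1,3-acyl shift, or because the facial preference at C9′ is smaller than expected. The fallback uses known chemistry, sets out from 15 and comes back at 18. Soft enolisation of 15 (TMSOTf, Et3N, CH2Cl2, −78 → 0 °C) removes the isopropyl methine hydrogen and also silylates the tertiary alcohol, giving the silyl dienol ether F3. Kinetic protodesilylation (dilute HCl, THF, −20 °C) then protonates the α-carbon C9′ from the same exposed face and frees the 3′-hydroxyl to give 18.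

Step 5, the late aldol condensation, may fail because the enedione of ring A is sensitive to the basic surface or because the aldehyde self-condenses. The fallback uses known chemistry, sets out from 12 and comes back at 15. TMSOTf/Et3N converts 12 into the bis-silyl enol ether F1. A Mukaiyama aldol reaction with 13 (BF3·OEt2, CH2Cl2, −78 °C, acidic work-up) gives aldol 14. Mesylation of its secondary hydroxyl (MsCl, Et3N, 0 °C) gives the mesylate F2, which DBU eliminates to 15.

**Further compounds**
F0 | step 4 | none | none
F1 | step 5 | bis(trimethylsilyl) derivative of 12: C8′=C9′ silyl enol ether and 3′-O-silyl ether | C=1O[C@@]23C(=O)C=CC(=O)C2=C[C@@H]2[C@H](CC[C@]2(C)O[Si](C)(C)C)[C@@]3(C)C=1O[Si](C)(C)C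
F2 | step 5 | 10′-methanesulfonate of aldol 14 (diastereomer mixture at C9′ and C10′) | CC(C)C(OS(C)(=O)=O)C1O[C@@]23C(=O)C=CC(=O)C2=C[C@@H]2[C@H](CC[C@]2(C)O)[C@@]3(C)C1=O
F3 | step 6 | silyl dienol ether: 8′-(trimethylsilyloxy)-8′,9′-ene with 9′-(2-methylprop-1-enyl) and 3′-O-trimethylsilyl | CC(C)=CC=1O[C@@]23C(=O)C=CC(=O)C2=C[C@@H]2[C@H](CC[C@]2(C)O[Si](C)(C)C)[C@@]3(C)C=1O[Si](C)(C)C
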